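The target forms one for one from the coupling partner, so its ceiling in each flask is the partner charged as a fraction of the starting material, and the open question is how much of that fraction turns over within the run.

| setting | amber | blue | violet | ochre |
|---|---|---|---|---|
| starting material | 0.10 M | 0.10 M | 0.10 M | 0.10 M |
| coupling partner | 0.00200 M | 0.00600 M | 0.0200 M | 0.0600 M |
| catalyst | 1.1 mM | 1.1 mM | 1.1 mM | 1.1 mM |
| time | 1.5 min | 1.5 min | 1.5 min | 1.5 min |

    starting material + coupling partner + catalyst → target + catalyst, rate k1*[starting material]*[coupling partner]*[catalyst]/(1 + ([starting material]/sat1)) (sat1 = 13.1 mM, k1 = 8480 M⁻² s⁻¹)
    2 starting material → self-condensation product (k2 = 0.00189 M⁻¹ s⁻¹)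

- percent here means starting material units held: one self-condensation product counts as two
- two of one species on the left: rate k times its square, two consumed each time
- "hardly changes" means that all values lie within two and a half points (for a concentration: within two and a half percent of the largest)
- run time (amber): 1.5 min

1. amount of target at the end, in percent of the starting material charged for amber, blue, violet, ochre, in this order
2. the shape of the row from first to last (falls all the way / rises, then falls / hardly changes / rises all the way / falls, then rises)

**Partner's clock.** The coupling partner is the limiting reagent in each flask, and the catalyst returns at each turn. Self-condensation leaves the partner untouched, and the starting material's first half-life by that step alone, 44.1 min, is much longer than the run of 1.5 min. My own reckoning therefore starts with the starting material held at its charge, which stands 7.63 times above the constant sat. Step 1 then behaves as pseudo-first-order in partner, with the constant 0.108 s⁻¹.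

**Counting lifetimes.** That constant times the run time gives 9.72, the number of partner lifetimes in the run. The fraction of partner left is the exponential of minus this count, 0.00601 % of its own charge.

**Second round.** Ochre's partner takes 60.0 % of the starting material, so the first answer goes back in. With the starting material at 40.0 % of its charge, the constant becomes 0.0921 s⁻¹, slower than before. The count for ochre is then 8.28, still larger than the 4.61 lifetimes that bring partner to a hundredth of its charge. Ceiling times converted fraction gives 0.0200 for amber, 0.0600 for blue, 0.200 for violet and 0.600 for ochre. The steps from flask to flask along this row are 0.0400, 0.140 and 0.400 of the charge, so by this reckoning the row rises all the way.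

**The forecast.** It gives 2 %, 6 %, 20 % and 59.98 %, a row that rises all the way, on the ground that the partner is “essentially all converted in every run”. On the row, it and this reckoning stand together.

**The flasks.** Target reaches 2.00 %, 6.00 %, 20.0 % and 60.0 %, so the row rises all the way. In amber, the partner's half-life of 0.11 min, read at 0.107 min, is far shorter than the run of 1.5 min. That reading makes 9.71 lifetimes, beside the 9.72 counted, and amber's partner stands at 0.00623 % of its charge at the end. Violet, with its starting material taken at 80.0 % of the charge, has the constant 0.105 s⁻¹, so the fall of its partner to 2.00 % of its charge takes 0.621 min by the count, and violet's partner passes that mark at 0.617 min.

The rate constants stand for no real mixture.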